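## Retrosynthetic overview

- Ring A is closed last. Target 33 ⇐ 31 by oxidation of the C19 aldehyde and ester hydrolysis; 31 ⇐ trialdehyde 30 by a group-selective SmI2 pinacol cyclization that forms the C2–C3 bond, the 2β,3β-diol and the quaternary C4 in one operation.
- Enabling feature: C4 is a quaternary carbon carrying two carbonyl-level carbons (C3 and C19) beside C18, so it can be built as an achiral 2-methylmalonyl unit. C2/C3 is a cis-1,2-diol (pinacol retron) in a ring A whose chair is locked by the trans A/B fusion, with C20 axial on C10.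
- 30 ⇐ ring B by Knoevenagel condensation at the C5 aldehyde and intramolecular Michael addition/methylation (C5–C6 bond, C4 from a dithiomalonate); C10 is made quaternary by alkylation of the 20→12α lactone enolate.
- Lactone and ring D ⇐ C12 reduction/lactonization after a gold-catalysed Conia-ene closure (C13–C16); C8/C9 ⇐ catalytic desymmetrizing Michael addition on dienone 9 through a temporary cyclopentanone, opened again by retro-Claisen cleavage.
- Order of ring formation: ring C (Robinson annulation, then dienone), temporary five-membered ring (made and opened), ring D, δ-lactone, ring B, ring A.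

Key step: step 18

Remark (convention): carbons carry the gibberellane numbers C1–C20; α/β are those of the usual gibberellin drawing (H5, H9, C18 and the C15–C16 bridge β; C19, C20 and the oxygen on C12 α).

Assumption: the quinine-derived thiourea is taken to give the C8/C9 configuration drawn for 10; if the sense is opposite, the quinidine-derived pseudoenantiomer is used and nothing else changes.

## Route

Step 1
Reactants: 1 pent-4-ynal; 2 methyl (E)-4-bromo-3-methoxybut-2-enoate
Product: 4 methyl (E)-5-formyl-3-methoxyoct-2-en-7-ynoate (racemic), via enamine 3 (not isolated)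
Conditions: pyrrolidine (1.2 equiv), 4 Å MS, MeCN, 0 °C → rt; then 2, 60 °C; then H2O, rt
Reagents that add atoms: water, O
Why: Stork enamine alkylation: the pyrrolidine enamine 3 is C-alkylated by the reactive allylic bromide 2 and the iminium salt is hydrolysed, which attaches the masked acetoacetate arm to the carbon that becomes C8 (the new stereocentre is racemic and disappears at the dienone stage).

Step 2
Reactants: 4 methyl (E)-5-formyl-3-methoxyoct-2-en-7-ynoate; 5 but-3-en-2-one
Product: 7 methyl (E)-3-methoxy-4-[4-oxo-1-(prop-2-yn-1-yl)cyclohex-2-en-1-yl]but-2-enoate (racemic), via keto aldehyde 6 (not isolated)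
Conditions: NaOMe (0.2 equiv), MeOH, 0 → 50 °C
Reagents that add atoms: none
Why: Robinson annulation: Michael addition of the α-branched aldehyde enolate to methyl vinyl ketone gives 6 with the quaternary carbon C8, and intramolecular aldol condensation closes ring C as the 4,4-disubstituted cyclohexenone.

Step 3
Reactants: 7 methyl (E)-3-methoxy-4-[4-oxo-1-(prop-2-yn-1-yl)cyclohex-2-en-1-yl]but-2-enoate
Product: 9 methyl 3-oxo-4-[4-oxo-1-(prop-2-yn-1-yl)cyclohexa-2,5-dien-1-yl]butanoate, via dienone enol ether 8 (not isolated)
Conditions: DDQ (1.5 equiv), 1,4-dioxane, 100 °C; then 2 M HCl, THF, rt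
Reagents that add atoms: water, O
Why: DDQ dehydrogenation of the 4,4-disubstituted cyclohexenone gives the cross-conjugated dienone 8, in which C8 is prochiral, and acid hydrolysis of the β-methoxy enoate then unmasks the β-keto ester (no stereocentre remains).

Step 4
Reactants: 9 methyl 3-oxo-4-[4-oxo-1-(prop-2-yn-1-yl)cyclohexa-2,5-dien-1-yl]butanoate
Product: 10 methyl 2,6-dioxo-3a-(prop-2-yn-1-yl)-2,3,3a,6,7,7a-hexahydro-1H-indene-1-carboxylate (cis-fused; 8β-propargyl and 9β-H; C10 epimers in equilibrium with the enol)
Conditions: quinine-derived 3,5-bis(trifluoromethyl)phenyl thiourea (10 mol %), toluene, −20 °C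
Reagents that add atoms: none
Why: Organocatalytic desymmetrizing intramolecular Michael addition (5-exo-trig) of the β-keto ester carbon C10 to one enone arm: the three-atom tether enforces the cis ring fusion, which fixes C9 relative to C8, and the bifunctional thiourea–amine catalyst chooses between the two enantiotopic enone arms, which fixes both centres absolutely.

Step 5
Reactants: 10 cis-hydrindenedione β-keto ester
Product: 11 methyl 1-(dimethoxymethyl)-2,6-dioxo-3a-(prop-2-yn-1-yl)-2,3,3a,6,7,7a-hexahydro-1H-indene-1-carboxylate (ring fusion as in 10; quaternary C10 of unassigned configuration)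
Conditions: HC(OMe)3, BF3·OEt2, CH2Cl2, −30 °C; then 10, i-Pr2NEt, −78 → 0 °C
Reagents that add atoms: trimethyl orthoformate, COC(OC)OC
Why: C-alkylation of the β-keto ester enol by the dimethoxycarbenium ion formed from the orthoformate and BF3 (an α-formylation equivalent) introduces C5 at the aldehyde oxidation level and makes C10 quaternary, so that the β-keto ester can no longer enolize and can be cleaved in step 6 (the C10 configuration is lost there).

Step 6
Reactants: 11 quaternary β-keto ester acetal
Product: 12 methyl 3,3-dimethoxy-2-[2-(2-methoxy-2-oxoethyl)-5-oxo-2-(prop-2-yn-1-yl)cyclohex-3-en-1-yl]propanoate (C8 acetate arm and C9 side chain cis, both α; propargyl β; C10 epimers)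
Conditions: NaOMe (0.3 equiv), MeOH, 0 °C
Reagents that add atoms: methanol, CO
Why: Retro-Claisen (retro-Dieckmann) cleavage: methoxide adds to the strained, non-enolizable ketone and the C7–C10 bond breaks, which opens the temporary ring to the C8 acetate arm and the C9 side chain held cis as set in step 4; C10 is protonated unselectively, which is harmless because it is enolized again in step 10.

Step 7
Reactants: 12 cyclohexenone diester acetal
Product: 14 methyl 2-[5-(tert-butyldimethylsilyloxy)-2-(2-methoxy-2-oxoethyl)-2-(prop-2-yn-1-yl)cyclohex-4-en-1-yl]-3,3-dimethoxypropanoate (configuration as in 12), via lithium enolate 13 (not isolated)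
Conditions: LiBH(s-Bu)3 (L-Selectride), THF, −78 °C; then TBSOTf, −78 → −40 °C
Reagents that add atoms: tert-butyldimethylsilyl trifluoromethanesulfonate, CC(C)(C)[Si](C)(C)OS(=O)(=O)C(F)(F)F
Why: Conjugate reduction of the β-unsubstituted enone by L-Selectride and O-silylation of the enolate 13 give the C12–C13 silyl enol ether regiospecifically (no new stereocentre).

Step 8
Reactants: 14 silyl enol ether
Product: 15 methyl 3,3-dimethoxy-2-[1-(2-methoxy-2-oxoethyl)-6-methylidene-4-oxobicyclo[3.2.1]octan-2-yl]propanoate (rings C and D; C15–C16 bridge β; C9 side chain α)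
Conditions: (Ph3P)AuCl (5 mol %), AgBF4 (5 mol %), CH2Cl2/MeOH 10:1, rt
Reagents that add atoms: none
Why: Gold-catalysed Conia-ene-type carbocyclization: the silyl enol ether carbon C13 attacks the gold-activated alkyne at C16 (5-exo-dig) and protodeauration by methanol leaves the exocyclic methylene, which closes ring D as the bicyclo[3.2.1]octanone; the two-carbon bridge can only span the face that carries the C8 propargyl group, so C13 follows from C8.

Step 9
Reactants: 15 bicyclo[3.2.1]octanone
Product: 17 δ-lactone of the 12α-alcohol onto C20 (C20–O–C12 bridge on the α-face; C8–CH2CO2Me kept; C10 bears H and CH(OMe)2 as epimers), via hydroxy diester 16 (not isolated)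
Conditions: NaBH4, MeOH, −20 → 0 °C; then PPTS (cat.), toluene, 40 °C
Reagents that add atoms: none
Why: Diastereoselective ketone reduction and lactonization: hydride attacks the C12 ketone from the β-face because the α-face is shielded 1,3-diaxially by the C9 side chain, and the resulting axial 12α-alcohol 16 closes the six-membered lactone onto the C20 ester (the C7 ester would require a seven-membered ring).

Step 10
Reactants: 17 δ-lactone; 18 tert-butyl(2-iodoethoxy)dimethylsilane
Product: 19 lactone alkylated at C10 with the 2-(tert-butyldimethylsilyloxy)ethyl group (C1–C2; axial on the lactone ring; anti to C8; β in the final skeleton) beside the CH(OMe)2 group (C5)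
Conditions: KN(SiMe3)2 (1.05 equiv), THF, −78 → −40 °C; then 18, DMPU, −40 → 0 °C
Reagents that add atoms: none
Why: Alkylation of the lactone enolate (the lactone α-proton is several pKa units more acidic than the protons of the C6 methylene ester): the iodide enters axially on the exo face of the bicyclic lactone, anti to the C9–C8 bond, which sets the quaternary C10 with C1 axial (β in the final skeleton) and the C5 acetal equatorial beside C8, as ring B requires.

Step 11
Reactants: 19 C10-quaternary lactone acetal
Product: 21 C5 aldehyde (formyl group on C10 in place of CH(OMe)2; otherwise as 19), via collidinium salt 20 (not isolated)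
Conditions: TESOTf, 2,4,6-collidine, CH2Cl2, 0 °C; then H2O, rt
Reagents that add atoms: water, O
Why: Chemoselective acetal cleavage: TESOTf activates one methoxy group, 2,4,6-collidine traps the oxocarbenium ion as the N,O-acetal salt 20 and water hydrolyses it to the C5 aldehyde under conditions that leave the TBS ether, the esters and the exocyclic alkene untouched (no stereocentre is affected).

Step 12
Reactants: 22 malonyl dichloride; 23 ethanethiol
Product: 24 S,S-diethyl propanebis(thioate)
Conditions: 23 (2.2 equiv in all), CH2Cl2, 0 °C → reflux, N2 sweep to remove HCl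
Reagents that add atoms: ethanethiol (the second equivalent of 23), CCS
Why: Twofold thioesterification of the diacid chloride: each acyl chloride group is attacked by one equivalent of ethanethiol with loss of HCl, and no amine base is used because it would convert malonyl dichloride into ketene-derived by-products; the resulting dithiomalonate carries thioesters that can later be reduced to aldehydes in the presence of esters.

Step 13
Reactants: 21 C5 aldehyde; 24 S,S-diethyl propanebis(thioate)
Product: 25 alkylidene dithiomalonate (C5H=C4(COSEt)2 on C10; otherwise as 21)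
Conditions: TiCl4, pyridine, THF, 0 °C → rt
Reagents that add atoms: none
Why: Knoevenagel condensation mediated by TiCl4/pyridine, which is effective for α-quaternary aldehydes, gives the doubly activated alkylidene dithiomalonate (symmetrical, so no alkene geometry and no stereocentre arises).

Step 14
Reactants: 25 alkylidene dithiomalonate
Product: 27 ring-A-seco gibberellane (ring B closed; H5 β; 6β-CO2Me; C4 = C(CH3)(COSEt)2 on the α-side of C5; C10 with β-CH2CH2OTBS and the 20→12α lactone), via lithium thiomalonate enolate 26 (not isolated)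
Conditions: LiN(SiMe3)2 (1.1 equiv), THF, −78 °C; then MeI, DMPU, −78 → 0 °C
Reagents that add atoms: iodomethane, CI
Why: Intramolecular Michael addition (5-exo-trig) of the C6 ester enolate to the alkylidene dithiomalonate closes ring B and the thiomalonate enolate 26 is methylated at C4: allylic 1,3-strain keeps the alkylidene terminus over the flat lactone carbonyl C20 (α) and not over the C1 methylene in the transition state, which gives H5 β, and the C6 ester takes the position trans to the C5 substituent (a cis isomer would be equilibrated in step 20).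

Step 15
Reactants: 27 bis(thioester) TBS ether
Product: 28 primary alcohol (C2–OH; otherwise as 27)
Conditions: HF·pyridine, pyridine, THF, 0 °C
Reagents that add atoms: none
Why: Desilylation of the primary TBS ether by buffered HF·pyridine, which leaves thioesters, ester and lactone intact (the alcohol is oxidized at once to avoid translactonization).

Step 16
Reactants: 28 primary alcohol
Product: 29 C2 aldehyde (C10–CH2–CHO; C4 still C(CH3)(COSEt)2)
Conditions: Dess–Martin periodinane, CH2Cl2, 0 °C → rt
Reagents that add atoms: none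
Why: Dess–Martin oxidation of the primary alcohol to the C2 aldehyde under neutral conditions.

Step 17
Reactants: 29 C2 aldehyde bis(thioester)
Product: 30 trialdehyde (C10–CH2–CHO and C4(CH3)(CHO)2; 7-methyl ester; 20→12α lactone; 16-methylene)
Conditions: Et3SiH (6 equiv), Pd/CaCO3 poisoned with Pb(OAc)2 (Lindlar catalyst), acetone, rt
Reagents that add atoms: none
Why: Fukuyama reduction: palladium-catalysed reduction of both thioesters by the hydrosilane gives the two formyl groups under neutral conditions that spare the methyl ester, the lactone, the aldehyde and, with the lead-poisoned catalyst, the exocyclic alkene; the trialdehyde is used without purification.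

Step 18
Reactants: 30 trialdehyde
Product: 31 2β,3β-dihydroxy-19-oxo gibberell-16-ene 7-methyl ester 20,12α-lactone (ring A closed; 4β-CH3; 4α-CHO)
Conditions: SmI2 (2.2 equiv, 0.1 M in THF), THF, −78 °C; then H2O (pH 7 buffer)
Reagents that add atoms: none
Why: Single-electron transfer from divalent samarium (SmI2) to the unhindered C2 aldehyde gives a ketyl radical anion that adds to one samarium-bound C4 formyl group, a second electron transfer gives the trivalent-samarium-bridged cis-diolate, and aqueous work-up gives the diol (the third formyl group remains because only 2.2 equivalents are used). The closest known reaction type is the SmI2-promoted intramolecular pinacol cyclization of 1,6-dialdehydes to cis-cyclohexane-1,2-diols, here in its diastereotopic-group-selective form. Ring A closes as a six-membered ring by ketyl–carbonyl coupling between C2 and C3, in a chair locked by the trans A/B fusion with C20 axial on C10 and H5 axial on C5. C4 is set by group selection: only two rotamers about C4–C5 can close, and the one that leaves the methyl group equatorial (β, anti to C10) is preferred over the one that puts it axial, gauche to both C6 and C10 and 1,3-diaxial to C20, so the α-formyl group stays as C19. C2 and C3 are set cis by the samarium bridge between the two oxygens, and on the β-face because an α-oxygen at C2 would be axial and 1,3-diaxial to both C19 and C20, which leaves O3 axial and O2 equatorial. The step needs group selectivity, face selectivity and chemoselectivity against a three-membered pinacol of the geminal diformyl unit; the first two follow from the locked chair, the last from the strain of a cyclopropanediol against the strain-free six-membered closure at low temperature.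

Step 19
Reactants: 31 diol aldehyde
Product: 32 2β,3β-dihydroxy gibberell-16-ene-19-oic acid 7-methyl ester 20,12α-lactone
Conditions: NaClO2, NaH2PO4, 2-methyl-2-butene, t-BuOH/H2O, 0 °C → rt
Reagents that add atoms: sodium chlorite, [Na+].[O-]Cl=O
Why: Pinnick oxidation converts the hindered axial aldehyde into the C19 carboxylic acid without touching the diol or the alkene (2-methyl-2-butene removes hypochlorous acid).

Step 20
Reactants: 32 19-acid 7-methyl ester
Product: 33 target CNP0212122.1 (2β,3β-dihydroxy gibberell-16-ene-7,19-dioic acid 20,12α-lactone)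
Conditions: LiOH, THF/H2O, 40 °C; then 1 M HCl to pH 2
Reagents that add atoms: lithium hydroxide, [Li+].[OH-]
Why: Saponification of the C7 methyl ester by LiOH, under which C6 can equilibrate to the more stable β-carboxyl trans to the C5 substituent, and acidification, which closes the rigid δ-lactone again if it has opened, should give the target.

## Compound list

1 | pent-4-ynal | C#CCCC=O | starting material
2 | methyl (E)-4-bromo-3-methoxybut-2-enoate | COC(=O)/C=C(\CBr)OC | starting material
3 | (E)-1-(pent-1-en-4-yn-1-yl)pyrrolidine | C#CC/C=C/N1CCCC1 | intermediate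
4 | methyl (E)-5-formyl-3-methoxyoct-2-en-7-ynoate (racemic) | COC(=O)/C=C(/OC)CC(C=O)CC#C | intermediate
5 | but-3-en-2-one (methyl vinyl ketone) | C=CC(C)=O | starting material
6 | methyl (E)-5-formyl-3-methoxy-5-(3-oxobutyl)oct-2-en-7-ynoate (racemic) | COC(=O)/C=C(/OC)CC(C=O)(CC#C)CCC(C)=O | intermediate
7 | methyl (E)-3-methoxy-4-[4-oxo-1-(prop-2-yn-1-yl)cyclohex-2-en-1-yl]but-2-enoate (racemic) | COC(=O)/C=C(/OC)CC1(CC#C)C=CC(=O)CC1 | intermediate
8 | methyl (E)-3-methoxy-4-[4-oxo-1-(prop-2-yn-1-yl)cyclohexa-2,5-dien-1-yl]but-2-enoate | COC(=O)/C=C(/OC)CC1(CC#C)C=CC(=O)C=C1 | intermediate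
9 | methyl 3-oxo-4-[4-oxo-1-(prop-2-yn-1-yl)cyclohexa-2,5-dien-1-yl]butanoate | COC(=O)CC(=O)CC1(CC#C)C=CC(=O)C=C1 | intermediate
10 | methyl 2,6-dioxo-3a-(prop-2-yn-1-yl)-2,3,3a,6,7,7a-hexahydro-1H-indene-1-carboxylate, cis-fused (8β-propargyl, 9β-H; C10 epimers) | C#CC[C@@]12CC(=O)C(C(=O)OC)[C@@H]1CC(=O)C=C2 | intermediate
11 | methyl 1-(dimethoxymethyl)-2,6-dioxo-3a-(prop-2-yn-1-yl)-2,3,3a,6,7,7a-hexahydro-1H-indene-1-carboxylate (ring fusion as 10; C10 unassigned) | C#CC[C@@]12CC(=O)C(C(OC)OC)(C(=O)OC)[C@@H]1CC(=O)C=C2 | intermediate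
12 | methyl 3,3-dimethoxy-2-[2-(2-methoxy-2-oxoethyl)-5-oxo-2-(prop-2-yn-1-yl)cyclohex-3-en-1-yl]propanoate (acetate arm and C9 side chain cis; C10 epimers) | C#CC[C@]1(CC(=O)OC)C=CC(=O)C[C@H]1C(C(OC)OC)C(=O)OC | intermediate
13 | lithium C12–C13 enolate from conjugate reduction of 12 | C#CC[C@]1(CC(=O)OC)CC=C([O-])C[C@H]1C(C(OC)OC)C(=O)OC.[Li+] | intermediate
14 | methyl 2-[5-(tert-butyldimethylsilyloxy)-2-(2-methoxy-2-oxoethyl)-2-(prop-2-yn-1-yl)cyclohex-4-en-1-yl]-3,3-dimethoxypropanoate | C#CC[C@]1(CC(=O)OC)CC=C(O[Si](C)(C)C(C)(C)C)C[C@H]1C(C(OC)OC)C(=O)OC | intermediate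
15 | methyl 3,3-dimethoxy-2-[1-(2-methoxy-2-oxoethyl)-6-methylidene-4-oxobicyclo[3.2.1]octan-2-yl]propanoate | C=C1C[C@]2(CC(=O)OC)C[C@H]1C(=O)C[C@H]2C(C(OC)OC)C(=O)OC | intermediate
16 | 12α-alcohol of 15 (hydroxy diester) | C=C1C[C@]2(CC(=O)OC)C[C@H]1[C@@H](O)C[C@H]2C(C(OC)OC)C(=O)OC | intermediate
17 | 20→12α δ-lactone with C8–CH2CO2Me; C10 bearing H and CH(OMe)2 (C10 epimers) | C=C1C[C@]2(CC(=O)OC)C[C@H]1[C@@H]1C[C@H]2C(C(OC)OC)C(=O)O1 | intermediate
18 | tert-butyl(2-iodoethoxy)dimethylsilane | CC(C)(C)[Si](C)(C)OCCI | starting material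
19 | C10-quaternary lactone: C10 bears CH(OMe)2 (C5) and CH2CH2OTBS (C1–C2, anti to C8) | C=C1C[C@]2(CC(=O)OC)C[C@H]1[C@@H]1C[C@H]2[C@@](C(OC)OC)(CCO[Si](C)(C)C(C)(C)C)C(=O)O1 | intermediate
20 | 2,4,6-trimethylpyridinium N,O-acetal triflate derived from 19 | C=C1C[C@]2(CC(=O)OC)C[C@H]1[C@@H]1C[C@H]2[C@@](C(OC)[n+]2c(C)cc(C)cc2C)(CCO[Si](C)(C)C(C)(C)C)C(=O)O1.[O-]S(=O)(=O)C(F)(F)F | intermediate
21 | C5 aldehyde (formyl on quaternary C10) | C=C1C[C@]2(CC(=O)OC)C[C@H]1[C@@H]1C[C@H]2[C@@](C=O)(CCO[Si](C)(C)C(C)(C)C)C(=O)O1 | intermediate
22 | malonyl dichloride | O=C(Cl)CC(Cl)=O | starting material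
23 | ethanethiol | CCS | starting material
24 | S,S-diethyl propanebis(thioate) | CCSC(=O)CC(=O)SCC | intermediate
25 | alkylidene dithiomalonate (C5H=C4(COSEt)2 on C10) | C=C1C[C@]2(CC(=O)OC)C[C@H]1[C@@H]1C[C@H]2[C@@](C=C(C(=O)SCC)C(=O)SCC)(CCO[Si](C)(C)C(C)(C)C)C(=O)O1 | intermediate
26 | lithium thiomalonate enolate after ring B closure | C=C1C[C@]23C[C@H]1[C@@H]1C[C@H]2[C@@](CCO[Si](C)(C)C(C)(C)C)(C(=O)O1)[C@H]([C@@H]3C(=O)OC)C(C(=O)SCC)=C([O-])SCC.[Li+] | intermediate
27 | ring-A-seco gibberellane: H5 β, 6β-CO2Me, C4 = C(CH3)(COSEt)2, C10–CH2CH2OTBS (β), 20→12α lactone | C=C1C[C@]23C[C@H]1[C@@H]1C[C@H]2[C@@](CCO[Si](C)(C)C(C)(C)C)(C(=O)O1)[C@H]([C@@H]3C(=O)OC)C(C)(C(=O)SCC)C(=O)SCC | intermediate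
28 | primary alcohol (C2–OH) from 27 | C=C1C[C@]23C[C@H]1[C@@H]1C[C@H]2[C@@](CCO)(C(=O)O1)[C@H]([C@@H]3C(=O)OC)C(C)(C(=O)SCC)C(=O)SCC | intermediate
29 | C2 aldehyde bis(thioester) | C=C1C[C@]23C[C@H]1[C@@H]1C[C@H]2[C@@](CC=O)(C(=O)O1)[C@H]([C@@H]3C(=O)OC)C(C)(C(=O)SCC)C(=O)SCC | intermediate
30 | trialdehyde: C10–CH2CHO and C4(CH3)(CHO)2 | C=C1C[C@]23C[C@H]1[C@@H]1C[C@H]2[C@@](CC=O)(C(=O)O1)[C@H]([C@@H]3C(=O)OC)C(C)(C=O)C=O | intermediate
31 | 2β,3β-dihydroxy-19-oxo gibberell-16-ene 7-methyl ester 20,12α-lactone | C=C1C[C@]23C[C@H]1[C@@H]1C[C@H]2[C@@]2(C[C@H](O)[C@H](O)[C@@](C)(C=O)[C@H]2[C@@H]3C(=O)OC)C(=O)O1 | intermediate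
32 | 2β,3β-dihydroxy gibberell-16-ene-19-oic acid 7-methyl ester 20,12α-lactone | C=C1C[C@]23C[C@H]1[C@@H]1C[C@H]2[C@@]2(C[C@H](O)[C@H](O)[C@@](C)(C(=O)O)[C@H]2[C@@H]3C(=O)OC)C(=O)O1 | intermediate
33 | CNP0212122.1 | C=C1C[C@]23C[C@H]1[C@@H]1C[C@H]2[C@@]2(C[C@H](O)[C@H](O)[C@@](C)(C(=O)O)[C@H]2[C@@H]3C(=O)O)C(=O)O1 | target

## Step count and risks

Total step count: 20. Longest linear sequence: 19 steps (steps 1–11 and 13–20; step 12 makes 24 in one step).

**Step 18 (key step).** What may go wrong: coupling of the C2 ketyl with the other formyl group (giving the C4 epimer), self-coupling of the geminal diformyl unit to a cyclopropanediol, or loss of a formyl group by retro-Claisen cleavage before ring A forms. Fallback (group selection is separated from the C–C bond formation, so no 1,3-dialdehyde is needed): it sets out from 27. A hydrolase of the esterase class (for example pig liver esterase, pH 7 buffer/acetone, chosen by screening for the isomer drawn) hydrolyses one of the two diastereotopic thioesters to the half-acid F1, which already holds the C19 acid. HF·pyridine then gives the alcohol F2, Dess–Martin oxidation gives the aldehyde F3, and Fukuyama reduction of the remaining thioester gives the 1,6-dialdehyde acid F4. As its lithium carboxylate, F4 undergoes the ordinary SmI2 pinacol cyclization and comes back to the route at 32.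

**Step 14.** What may go wrong: poor facial selectivity at C5, if the alkylidene reacts through the rotamer that puts C4 on the β-face; C5 cannot be corrected afterwards. Fallback (C5 is made trigonal and hydrogen is delivered from the open face): it sets out from 25. The same enolate cyclization is quenched with PhSeCl in place of MeI to give the selenide F5 (either C5 epimer). Oxidation with H2O2 and syn-elimination of the selenoxide give the tetrasubstituted alkylidene dithiomalonate F6. Conjugate reduction with SmI2/H2O in THF protonates C5 from the β-face and gives the malonate F7, and methylation (K2CO3, MeI, acetone) comes back to the route at 27.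

**Step 17.** What may go wrong: slow reduction of the two hindered thioesters, isomerization or reduction of the exocyclic alkene by palladium hydride, and decomposition of the diformyl unit over a long reaction time. Fallback (reduction to the alcohol level and re-oxidation instead of direct partial reduction): it sets out from 27. NaBH4 in EtOH/THF at 0 °C reduces only the thioesters and gives the 1,3-diol F8, HF·pyridine gives the triol F9, and a threefold Dess–Martin oxidation comes back to the route at 30.

Further compounds
F1 | step 18 | half-acid: C4 = C(CH3)(CO2H)(COSEt) with the acid as C19; TBS ether | C=C1C[C@]23C[C@H]1[C@@H]1C[C@H]2[C@@](CCO[Si](C)(C)C(C)(C)C)(C(=O)O1)[C@H]([C@@H]3C(=O)OC)[C@](C)(C(=O)O)C(=O)SCC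
F2 | step 18 | alcohol from F1 (C2–OH) | C=C1C[C@]23C[C@H]1[C@@H]1C[C@H]2[C@@](CCO)(C(=O)O1)[C@H]([C@@H]3C(=O)OC)[C@](C)(C(=O)O)C(=O)SCC
F3 | step 18 | C2 aldehyde from F2 | C=C1C[C@]23C[C@H]1[C@@H]1C[C@H]2[C@@](CC=O)(C(=O)O1)[C@H]([C@@H]3C(=O)OC)[C@](C)(C(=O)O)C(=O)SCC
F4 | step 18 | 1,6-dialdehyde acid (C2 and C3 formyl; C19 acid) | C=C1C[C@]23C[C@H]1[C@@H]1C[C@H]2[C@@](CC=O)(C(=O)O1)[C@H]([C@@H]3C(=O)OC)[C@](C)(C(=O)O)C=O
F5 | step 14 | C4 phenylselenide of the cyclized dithiomalonate (C5 and C6 epimers) | C=C1C[C@]23C[C@H]1[C@@H]1C[C@H]2[C@@](CCO[Si](C)(C)C(C)(C)C)(C(=O)O1)C(C3C(=O)OC)C([Se]c4ccccc4)(C(=O)SCC)C(=O)SCC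
F6 | step 14 | tetrasubstituted alkylidene dithiomalonate on ring B (C5=C4) | C=C1C[C@]23C[C@H]1[C@@H]1C[C@H]2[C@@](CCO[Si](C)(C)C(C)(C)C)(C(=O)O1)C(=C(C(=O)SCC)C(=O)SCC)C3C(=O)OC
F7 | step 14 | dithiomalonate with H5 β (C4–H) | C=C1C[C@]23C[C@H]1[C@@H]1C[C@H]2[C@@](CCO[Si](C)(C)C(C)(C)C)(C(=O)O1)[C@H]([C@@H]3C(=O)OC)C(C(=O)SCC)C(=O)SCC
F8 | step 17 | 1,3-diol: C4 = C(CH3)(CH2OH)2; TBS ether | C=C1C[C@]23C[C@H]1[C@@H]1C[C@H]2[C@@](CCO[Si](C)(C)C(C)(C)C)(C(=O)O1)[C@H]([C@@H]3C(=O)OC)C(C)(CO)CO
F9 | step 17 | triol from F8 | C=C1C[C@]23C[C@H]1[C@@H]1C[C@H]2[C@@](CCO)(C(=O)O1)[C@H]([C@@H]3C(=O)OC)C(C)(CO)CO
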